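The numbers in the tables were computed with made-up constants.

If the coupling partner serves both the left-handed substrate and the protic impurity, the excess asked for depends on how much partner the impurity takes.

| flask | left-handed substrate | right-handed substrate | coupling partner | protic impurity | precatalyst | remark | time |
|---|---|---|---|---|---|---|---|
| delta | 0.20 M | 0.20 M | 0.12 M | 0.10 M | 0.22 mM | run made earlier |  |
| zeta | 0.20 M | 0.20 M | 0.48 M | 0.10 M | 0.22 mM | run made earlier |  |
| flask | 0.20 M | 0.20 M | 0.240 M | 0.100 M | 0.22 mM |  | 6.0 min |

| run | time / min | right-handed substrate / % | left-handed substrate / % | left-handed product / % |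
|---|---|---|---|---|
| delta | 0.200 | 50 | 48 | 0 |
| delta | 0.500 | 49 | 51 | 3 |
| delta | 1.00 | 50 | 45 | 4 |
| delta | 1.50 | 50 | 44 | 8 |
| delta | 2.00 | 51 | 41 | 11 |
| delta | 3.00 | 49 | 36 | 14 |
| delta | 4.00 | 52 | 34 | 10 |
| zeta | 0.500 | 52 | 33 | 15 |
| zeta | 1.00 | 50 | 14 | 38 |
| zeta | 1.50 | 52 | 3 | 47 |
| zeta | 2.00 | 49 | 3 | 51 |
| zeta | 2.50 | 48 | 1 | 47 |
| zeta | 3.00 | 49 | 2 | 50 |
| zeta | 4.00 | 46 | 1 | 49 |

(standard deviation of a reading: 2 percentage points)

- free catalyst is single-handed; left-handed substrate and right-handed substrate are mirror images of each other, charged as a racemate, each of them at the stated concentration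

1. whether the excess of right-handed substrate over left-handed substrate among what is left of the two reaches 80 % by 6.0 min (no / yes)
2. the highest excess of right-handed substrate over left-handed substrate among what is left of the two up to 6.0 min

Right-handed substrate stays near its charge in both earlier runs, so we treat it as standing and follow the left-handed substrate. We call the partner not found as consumed left-handed substrate the toll. Taking the partner in delta as consumed by the last reading, the toll read there is 0.0560 M. We suppose the impurity reacts with the partner in a bimolecular step, so the logarithm of its fall grows with [coupling partner] integrated over time. Delta's reading gives 0.821, and we carry this as the exposure, the natural logarithm of impurity charged over impurity remaining at the close of the reaction.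

Two extreme versions of the flask can be solved at once. If the toll stayed as in delta, 0.0160 M of left-handed substrate would remain and the excess would be 85.2 %. If the whole impurity charge were quenched, 0.0600 M would remain and the excess would be 53.8 %.

We expect the flask between them: its partner charge is twice delta's, and we take the impurity charge as the ceiling of the toll. Assuming that the partner lasts as long in the flask as in delta, our estimate of the exposure doubles to 1.64, and our estimate of the toll is 0.0806 M, above delta's toll and below the impurity charge. On this reckoning 0.0406 M of left-handed substrate remains, so our estimated excess is 66.2 %, short of the level.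

The forecast answers "no", with a top of 77 % (from 62 % to 90 %), holding that the “impurity appears to take a fixed share of partner”.

The flask gives "no", with a top of 62.5 %.

    coupling partner → decomposition product (k = 2.10 × 10⁻⁵ s⁻¹)
    coupling partner + catalyst intermediate B → free catalyst + right-handed product (k = 3.40 M⁻¹ s⁻¹)
    coupling partner + protic impurity → quenched reagent (k = 0.0890 M⁻¹ s⁻¹)
    coupling partner + catalyst intermediate A → free catalyst + left-handed product (k = 87.0 M⁻¹ s⁻¹)
    free catalyst + left-handed substrate ⇌ catalyst intermediate A (K = 160 M⁻¹, k = 1700 M⁻¹ s⁻¹)
    coupling partner + precatalyst → free catalyst + spent reagent (k = 0.0810 M⁻¹ s⁻¹)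
    free catalyst + right-handed substrate ⇌ catalyst intermediate B (K = 6.40 M⁻¹, k = 1400 M⁻¹ s⁻¹)

In the flask, 17 % of the impurity charge remains after 6.00 min, an exposure of 1.75, and the coupling partner, the limiting reagent, stands at 0.92 % of its charge. The quench is the main reason for the shortfall: without that step, the flask's top reaches >99.9 %. For the neighbour with 0.060 M of impurity, the flask's exposure gives an estimated toll of 0.0495 M and an estimated excess of 90.9 %. The computed neighbour has a top of 83.1 %.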